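The readings were generated by integration from invented constants; noise was put on by code.

Time is held here: Z goes in over 15 min and the flasks are read at 25 min, while the charge of Z moves from 0.10 M to 0.50 M, with L following at 1.30 equiv.

| flask | Z | L | remark | time | volume of the second phase over the first |
|---|---|---|---|---|---|
| birch | 0.077 M (fed, over 15 min) | 1.3 equiv | run made earlier |  |  |
| beta | 0.10 M (fed, over 15 min) | 1.30 equiv |  | 25 min | 0.50 |
| zeta | 0.25 M (fed, over 15 min) | 1.30 equiv |  | 25 min | 0.50 |
| gamma | 0.15 M (fed, over 15 min) | 1.30 equiv |  | 25 min | 0.50 |
| theta | 0.50 M (fed, over 15 min) | 1.30 equiv |  | 25 min | 0.50 |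
| delta | 0.30 M (fed, over 15 min) | 1.30 equiv |  | 25 min | 0.50 |

birch run (percent of the Z charged)

| time / min | X / % |
|---|---|
| 2.00 | 0 |
| 6.00 | 1.1 |
| 12.0 | 1.1 |
| 20.0 | 5.0 |
| 25.0 | 7.6 |

(standard deviation of a reading: 0.5 percentage points)

1. the flasks by amount of X, in percent of the Z charged, highest first, at 25 min (beta / zeta / gamma / theta / delta)
2. the amount of X, in percent of the Z charged of the flask you put first, at 25 min
3. the amount of X, in percent of the Z charged of the flask you put last, at 25 min

- in the second phase: L; everything else is in the first
- charges count per volume of the first phase; a concentration in a rate is the amount of a species over the volume of its own phase; every rate counts per litre of the first phase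
- the analysis behind the earlier runs scatters by 0.5 percentage points, standard deviation
- the earlier runs hold the two phases in the same ratio of volumes as the flask asked about
- percentages count the whole charge, also what has not yet gone in
- a reading or a percentage of X counts all its forms, free or not

Birch forms X slowly, reaching 7.6% at 25.0 min, a reading with a scatter of 0.5 percentage points. If L is taken as steady, each Z has a constant chance per minute of reacting (a pseudo-first-order loss), and that chance grows with the L present. L is charged in equivalents of Z, so it grows in step with the charge c. With the same feed and the same clock, the exponent of the loss should then be proportional to c. Birch gives its factor: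

reach = −ln(1 − 7.6%) / 0.077 M = 1.03 M⁻¹

This reach is the exponent of the loss of Z at 25 min per molar of charge, and it is a reading with birch's scatter in it. The reckoning of this text then gives, with X as a fraction of the Z charged:

X = 1 − exp(−reach × c)

theta: 40.2%

beta: 9.79%

X rises with c on this reckoning, so theta stands first and beta last.

The forecast gives theta > delta > zeta > gamma > beta, on the ground that “percent X rises with charge”. It puts theta at 34% (range 25% to 45%) and beta at 9.5% (range 8% to 11.5%). Its theta stands below the reckoning above, and its beta lies close to it.

The flasks give theta > delta > zeta > gamma > beta, with theta at 27.5% and beta at 8.38%. The order holds, beta falls inside its range, and the forecast's theta is 6.5 points too high.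

    Z + X ⇌ G, settled at all times (K = 150 M⁻¹)
    Q ⇌ L, rate k2*([Q] - [L]/K2) per volume of the first phase (partition coefficient = 12.7, kL = 0.0320 s⁻¹)
    Z + Q → X (k = 0.00517 M⁻¹ s⁻¹)

At 25 min theta holds 45.8% of its Z free beside 27.5% of X, so free Z has fallen by twice the X; G, counted as two, stands at 53.4%. With the reach kept and two Z lost per X, the line becomes X = (1 − exp(−2 × reach × c)) / 2, which gives 32.1% for theta. The neighbour charged with 0.85 M of Z, its recipe otherwise theta's, reckons to 41.3% this way. That flask gives 35.6% of X.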